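Readings and results were computed from invented constants; noise was put on by code.

If the dissolved gas is a reagent and the step that consumes it runs both ways, the product curve of the spring run, which is the very flask asked about, must stop at a fixed ratio c(product)/c(starting material), and I can read that ratio from the way its slope falls.

all flasks: gas phase 200 mM (held); free catalyst 15 mM

|  | starting material | remark | time |
|---|---|---|---|
| spring | 3 M | the very flask that is asked about, followed so far |  |
| flask | 3.0 M |  | 2.5 d |

spring run (percent of the starting material charged)

| time / h | product / % |
|---|---|
| 5.00 | 13.8 |
| 10.0 | 25.8 |
| 15.0 | 35.9 |
| 20.0 | 44.2 |
| 25.0 | 51.1 |

(standard deviation of a reading: 0.3 percentage points)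

- the numbers in the tables scatter with a standard deviation of 0.3 percentage points
- at the start none of the gas phase is in solution

- the product standing at 2.5 d, as a percentage of the starting material charged
- the change that raises the amount of product at 2.5 d, in percent of the starting material charged most ("none" if none brings more than 2 percentage points) (alder / maple / larch / none)
- amount of product at 2.5 d, in percent of the starting material charged, after larch

- alder: doubling the saturation concentration of gas phase, all else as stated
- maple: doubling the transfer coefficient of the gas phase, all else as stated
- larch: doubling the amount of free catalyst, all else as stated

I take the slope as the gas supply, proportional to the gap between saturation and c(dissolved gas), and I let c(dissolved gas) follow its balance value, proportional to c(product)/c(starting material); the slope then falls on a straight line in that ratio. Between the first two readings the spring run climbs 0.0240 /h at a ratio of 0.247, and between the last two 0.0138 /h at 0.910, so the line reaches zero at 1.81, the stopping ratio. Traced back, the line starts at a slope of 0.0278 /h, and the last slope is half of that. The curve bends towards a level of 64.4 % with a time constant of 8.25 h. Since the 35.0 h after the last reading are far longer than this, the gap shrinks to 0.19 percentage points, and I commit to 64.2 %, which is thermodynamic control. Doubling the saturation (alder) doubles the stopping ratio and lifts the level to 78.3 %. Maple and larch should hasten the approach and leave the level, and that remaining gap is less than the margin, so I expect larch to stay near my 64.2 %.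

The forecast differs from my reckoning: it gives 78 %, names larch as best and puts that change at 93 %, holding that “The droop suggests slow catalyst loss or product binding of free catalyst”.

The flask stands at 62.7 % after 2.5 d, and after 25.0 d it stands at 63.2 %, with 36.8 % of the starting material left. The best change is alder, worth 15 points, against 0.56 points for maple and 0.27 points for larch, which reaches 62.9 %.

    gas phase ⇌ dissolved gas, rate k1*(csat - [dissolved gas]) (kL = 1.50 × 10⁻⁴ /s)
    starting material + dissolved gas + free catalyst ⇌ free catalyst + product (K = 8.60 /M, k = 0.0240 /M²/s)
    free catalyst → spent catalyst (k = 9.00 × 10⁻⁷ /s)

Against my stopping ratio of 1.81, read from the spring run, the ratio c(product)/c(starting material) of the flask stands at 1.72 after 25.0 d, and the alder flask, at 77.5 % after 2.5 d, stands at 3.44, twice that.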